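**Plan**
1. Locants: oxolanone ring O1, C2 (chain), C3 (CO2H), C4 (=CH2), C5 (C=O); chain C1'–C14' counted from C2; terminal carboxyl C15'. The retrosynthesis cuts C4=CH2 first, then the C5'–C6' CH2–CH2 bond inside the tether, and last the ring bonds C2–C3 (aldol) and O1–C5 (lactonisation).
2. Enabling feature: the tether between ring C2 and C15' is an unbranched polymethylene chain with no heteroatom. C5' and C6' therefore have the same polarity and no polar handle, yet each is a plain primary carbon that can be generated as an unstabilised primary radical from a carboxylate. The three carboxyl-level carbons that must survive (C5, the C3 carboxyl, C15') are held as lactone, imide and methyl ester.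
3. Forward order: the oxolanone ring is built first (aldol/lactonisation). The side-chain alkene is cut to an acid, and the chain is joined by crossed Kolbe electrolysis with loss of two CO2. Unmasking follows, and alpha-methylenation comes last because an acrylate would trap radicals.
4. Stereochemistry: both centres come from one Evans syn-aldol with the L-valine-derived oxazolidinone (syn adduct = trans-(2R,3S) lactone). The auxiliary stays on as the protecting group of the C3 carboxyl through the electrolysis.

Key step: step 5

Assumption: 11-methoxy-11-oxoundecanoic acid (the half methyl ester of undecanedioic acid) is taken as a catalogue compound.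

**Step 1**
Reactants: 1 (4S)-4-(propan-2-yl)-1,3-oxazolidin-2-one; 2 methyl 4-chloro-4-oxobutanoate
Product: 4 methyl 4-oxo-4-[(4S)-2-oxo-4-(propan-2-yl)-1,3-oxazolidin-3-yl]butanoate, via N-lithio oxazolidinone 3 (not isolated)
Conditions: n-BuLi (1.0 equiv), THF, −78 °C; then 2, −78 → 0 °C
Reagents that add atoms: n-butyllithium [Li]CCCC (its lithium sits only in 3)
Why: N-acylation of a lithiated Evans auxiliary, in which the acid chloride of 2 reacts far faster than its methyl ester and the auxiliary stereocenter is not involved.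

**Step 2**
Reactants: 5 oct-7-en-1-ol
Product: 6 oct-7-enal
Conditions: TEMPO (10 mol %), PhI(OAc)2 (1.1 equiv), CH2Cl2, rt
Reagents that add atoms: none
Why: the oxoammonium (TEMPO/PhI(OAc)2) oxidation of a primary alcohol stops at the aldehyde in the absence of water, leaves the terminal alkene alone and forms no stereocenter.

**Step 3**
Reactants: 4 methyl 4-oxo-4-[(4S)-2-oxo-4-(propan-2-yl)-1,3-oxazolidin-3-yl]butanoate; 6 oct-7-enal
Product: 10 (4S)-3-{[(2R,3S)-2-(hept-6-en-1-yl)-5-oxooxolan-3-yl]carbonyl}-4-(propan-2-yl)-1,3-oxazolidin-2-one, via Z-boron enolate 7 (not isolated), via boron aldolate 8 (not isolated), via syn-aldol hydroxy ester 9 (not isolated)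
Conditions: Bu2BOTf (1.15 equiv), Et3N (1.3 equiv), CH2Cl2, 0 °C; 6, −78 → 0 °C; pH 7 buffer/MeOH/30 % H2O2, 0 °C; crude + p-TsOH·H2O (10 mol %), CH2Cl2, rt
Reagents that add atoms: dibutylboron triflate CCCCB(CCCC)OS(=O)(=O)C(F)(F)F (its boron and butyl groups sit only in 7 and 8)
Why: Evans syn-aldol, in which soft enolisation occurs only next to the boron-bound imide to give Z-enolate 7, this adds to 6 through a chair Zimmerman–Traxler transition state on the face away from the isopropyl group to set the (2S,3R)-syn adduct 9, and acid-catalysed 5-exo-trig lactonisation onto the methyl ester turns syn into the trans-(2R,3S) oxolanone without touching either centre.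

**Step 4**
Reactants: 10 (4S)-3-{[(2R,3S)-2-(hept-6-en-1-yl)-5-oxooxolan-3-yl]carbonyl}-4-(propan-2-yl)-1,3-oxazolidin-2-one
Product: 11 6-[(2R,3S)-5-oxo-3-{[(4S)-2-oxo-4-(propan-2-yl)-1,3-oxazolidin-3-yl]carbonyl}oxolan-2-yl]hexanoic acid
Conditions: RuCl3·xH2O (3 mol %), NaIO4 (4.5 equiv), MeCN/EtOAc/H2O, 0 °C → rt
Reagents that add atoms: sodium periodate [Na+].[O-]I(=O)(=O)=O (oxygen, passed on through RuO4); water O
Why: RuO4-catalysed oxidative cleavage takes a terminal alkene to the acid one carbon shorter, and the lactone, the imide and the arene-free auxiliary are inert to it, so C2 and C3 stay as set.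

**Step 5**
Reactants: 11 6-[(2R,3S)-5-oxo-3-{[(4S)-2-oxo-4-(propan-2-yl)-1,3-oxazolidin-3-yl]carbonyl}oxolan-2-yl]hexanoic acid; 12 11-methoxy-11-oxoundecanoic acid
Product: 15 methyl 15-[(2R,3S)-5-oxo-3-{[(4S)-2-oxo-4-(propan-2-yl)-1,3-oxazolidin-3-yl]carbonyl}oxolan-2-yl]pentadecanoate, via oxolanyl-pentyl radical 13 (not isolated), via 10-methoxy-10-oxodecyl radical 14 (not isolated)
Conditions: undivided cell, smooth Pt anode/Pt cathode, 11 (1 equiv), 12 (5 equiv, part of it fed during the run), NaOMe (5 mol % of total CO2H, premixed with 12), MeOH, 15–25 °C, constant current ca. 150–200 mA cm−2, until 11 is consumed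
Reagents that add atoms: none
Why: Crossed Kolbe electrolysis: at smooth Pt under high current density each carboxylate gives up one electron and loses CO2, and the unstabilised primary radicals 13 and 14 combine in the crowded layer at the anode to form the C5'–C6' CH2–CH2 bond while protons are reduced to H2 at the cathode. The closest known reaction type is the crossed Kolbe coupling of a valuable fatty acid with an excess of a dicarboxylic acid half ester, a standard entry to long-chain esters. No ring is closed and no stereocenter is formed; C2 and C3 lie five and six bonds from the radical centre and are not disturbed in the weakly acidic medium. The step needs exactly two dischargeable carboxylates in the cell, which is secured because the C3 carboxyl is held as the imide of the auxiliary (isopropyl rather than benzyl, so no oxidisable arene), C5 as the lactone and C15' as a methyl ester. The radical path is favoured over the cationic (Hofer–Moest) path by the unbranched, donor-free alpha-CH2 of both acids, by Pt, by the low degree of neutralisation and by the high current density. Hetero- versus homocoupling is statistical, so cheap 12 is used in excess and partly fed, which also keeps the bulk acidic so that cathodic methoxide cannot reach the imide; the nonpolar dimer of 12 is removed by chromatography.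

**Step 6**
Reactants: 15 methyl 15-[(2R,3S)-5-oxo-3-{[(4S)-2-oxo-4-(propan-2-yl)-1,3-oxazolidin-3-yl]carbonyl}oxolan-2-yl]pentadecanoate
Product: 19 (2R,3S)-2-(14-carboxytetradecyl)-5-oxooxolane-3-carboxylic acid, via peroxy acid 16 (not isolated), via acid ester 17 (not isolated), via ring-opened trilithium salt 18 (not isolated)
Conditions: LiOH·H2O (2 equiv), 30 % H2O2 (5 equiv), THF/H2O 3:1, 0 °C; aq Na2SO3; LiOH (5 equiv), rt; CH2Cl2 wash (auxiliary recovered); 2 M HCl to pH 1, EtOAc
Reagents that add atoms: hydrogen peroxide OO; lithium hydroxide [Li+].[OH-]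
Why: hydroperoxide attacks the exocyclic imide carbonyl (standard LiOOH removal of an Evans auxiliary), hydroxide then saponifies the methyl ester and opens the lactone by acyl–oxygen cleavage, and acid recloses the gamma-lactone, so no bond at C2 or C3 is broken and the C3 carboxylate guards against epimerisation.

**Step 7**
Reactants: 19 (2R,3S)-2-(14-carboxytetradecyl)-5-oxooxolane-3-carboxylic acid
Product: 22 (2R,3S)-2-(14-carboxytetradecyl)-4-methylidene-5-oxooxolane-3-carboxylic acid, via alpha-carboxy lactone 20 (not isolated), via Mannich acid 21 (not isolated)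
Conditions: MeOMgOCO2Me (2 M in DMF, large excess), 135 °C, N2; cold 6 M HCl, EtOAc; crude 20, 37 % aq HCHO, PhNHMe, NaOAc, AcOH, rt
Reagents that add atoms: methyl magnesium carbonate COC(=O)O[Mg]OC (its CO2 sits only in 20 and 21); formaldehyde C=O; N-methylaniline CNc1ccccc1 (only in 21)
Why: Stiles carboxylation of the lactone alpha-CH2 (driven by the magnesium chelate) followed by decarboxylative Mannich methylenation is the standard endgame for alpha-methylene paraconic acids, the two carboxylates are inert, C3–H next to a carboxylate is not enolised, and trans is in any case the stable arrangement.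

**Compound list**
1 | (4S)-4-(propan-2-yl)-1,3-oxazolidin-2-one | CC(C)[C@H]1COC(=O)N1 | starting material
2 | methyl 4-chloro-4-oxobutanoate | COC(=O)CCC(=O)Cl | starting material
3 | N-lithio (4S)-4-(propan-2-yl)-1,3-oxazolidin-2-one (formed in the flask) | CC(C)[C@H]1COC(=O)N1[Li] | intermediate
4 | methyl 4-oxo-4-[(4S)-2-oxo-4-(propan-2-yl)-1,3-oxazolidin-3-yl]butanoate | CC(C)[C@H]1COC(=O)N1C(=O)CCC(=O)OC | intermediate
5 | oct-7-en-1-ol | C=CCCCCCCO | starting material
6 | oct-7-enal | C=CCCCCCC=O | intermediate
7 | Z-dibutylboron enolate of 4 (formed in the flask) | CCCCB(CCCC)O/C(=C\CC(=O)OC)N1C(=O)OC[C@@H]1C(C)C | intermediate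
8 | dibutylboron aldolate of the (2S,3R)-syn adduct (formed in the flask) | CC(C)[C@H]1COC(=O)N1C(=O)[C@@H](CC(=O)OC)[C@H](OB(CCCC)CCCC)CCCCCC=C | intermediate
9 | methyl (3S,4R)-4-hydroxy-3-{[(4S)-2-oxo-4-(propan-2-yl)-1,3-oxazolidin-3-yl]carbonyl}undec-10-enoate, the syn-aldol (not purified) | CC(C)[C@H]1COC(=O)N1C(=O)[C@@H](CC(=O)OC)[C@H](O)CCCCCC=C | intermediate
10 | (4S)-3-{[(2R,3S)-2-(hept-6-en-1-yl)-5-oxooxolan-3-yl]carbonyl}-4-(propan-2-yl)-1,3-oxazolidin-2-one | CC(C)[C@H]1COC(=O)N1C(=O)[C@H]2CC(=O)O[C@@H]2CCCCCC=C | intermediate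
11 | 6-[(2R,3S)-5-oxo-3-{[(4S)-2-oxo-4-(propan-2-yl)-1,3-oxazolidin-3-yl]carbonyl}oxolan-2-yl]hexanoic acid | CC(C)[C@H]1COC(=O)N1C(=O)[C@H]2CC(=O)O[C@@H]2CCCCCC(=O)O | intermediate
12 | 11-methoxy-11-oxoundecanoic acid | COC(=O)CCCCCCCCCC(=O)O | starting material
13 | 5-[(2R,3S)-3-(auxiliary-carbonyl)-5-oxooxolan-2-yl]pentyl radical (transient) | CC(C)[C@H]1COC(=O)N1C(=O)[C@H]2CC(=O)O[C@@H]2CCCC[CH2] | intermediate
14 | 10-methoxy-10-oxodecyl radical (transient) | COC(=O)CCCCCCCC[CH2] | intermediate
15 | methyl 15-[(2R,3S)-5-oxo-3-{[(4S)-2-oxo-4-(propan-2-yl)-1,3-oxazolidin-3-yl]carbonyl}oxolan-2-yl]pentadecanoate | CC(C)[C@H]1COC(=O)N1C(=O)[C@H]2CC(=O)O[C@@H]2CCCCCCCCCCCCCCC(=O)OC | intermediate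
16 | (2R,3S)-2-(15-methoxy-15-oxopentadecyl)-5-oxooxolane-3-carboperoxoic acid (formed in the flask) | OOC(=O)[C@H]1CC(=O)O[C@@H]1CCCCCCCCCCCCCCC(=O)OC | intermediate
17 | (2R,3S)-2-(15-methoxy-15-oxopentadecyl)-5-oxooxolane-3-carboxylic acid (formed in the flask) | OC(=O)[C@H]1CC(=O)O[C@@H]1CCCCCCCCCCCCCCC(=O)OC | intermediate
18 | trilithium (2S,3R)-3-hydroxyheptadecane-1,2,17-tricarboxylate (formed in the flask) | [Li+].[Li+].[Li+].[O-]C(=O)[C@@H](CC(=O)[O-])[C@H](O)CCCCCCCCCCCCCCC(=O)[O-] | intermediate
19 | (2R,3S)-2-(14-carboxytetradecyl)-5-oxooxolane-3-carboxylic acid | OC(=O)[C@H]1CC(=O)O[C@@H]1CCCCCCCCCCCCCCC(=O)O | intermediate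
20 | (2R,3S)-2-(14-carboxytetradecyl)-5-oxooxolane-3,4-dicarboxylic acid, C4 not defined (used crude) | OC(=O)C1C(=O)O[C@H](CCCCCCCCCCCCCCC(=O)O)[C@H]1C(=O)O | intermediate
21 | (2R,3S)-2-(14-carboxytetradecyl)-4-{[methyl(phenyl)amino]methyl}-5-oxooxolane-3,4-dicarboxylic acid, C4 not defined (formed in the flask) | CN(CC1(C(=O)O)C(=O)O[C@H](CCCCCCCCCCCCCCC(=O)O)[C@H]1C(=O)O)c2ccccc2 | intermediate
22 | (2R,3S)-2-(14-carboxytetradecyl)-4-methylidene-5-oxooxolane-3-carboxylic acid | C=C1C(=O)O[C@H](CCCCCCCCCCCCCCC(=O)O)[C@H]1C(=O)O | target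

**Total step count:** 7. **Longest linear sequence:** 6 (steps 1, 3, 4, 5, 6, 7; step 2 feeds step 3).

**Steps most likely to fail**

Step 5. Material may be lost to statistical homocoupling, to over-oxidation of the radicals to cations (ethers, alkenes), to fouling of the anode, or to slow methanolysis of the imide once the acid buffer runs low. The fallback replaces anodic radical–radical combination with reductive nickel catalysis on pre-activated esters, and it sets out from 11 and 12. Each acid is esterified with N-hydroxyphthalimide (DIC, cat. DMAP, CH2Cl2). This gives the N-hydroxyphthalimide ester of the lactone acid F1 and the N-hydroxyphthalimide ester of the half ester F2. The two are joined by a nickel-catalysed doubly decarboxylative C(sp3)–C(sp3) cross-coupling (NiCl2·glyme, terpyridine-type ligand, cathodic reduction with a sacrificial metal anode, DMF, rt, F2 in excess). This forms the same C5'–C6' bond under neutral, methanol-free conditions and rejoins the route at 15.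

Step 7. Carboxylation at 135 °C may stay incomplete in the presence of two carboxylates, the malonic-type acid may lose CO2 before the Mannich stage, or the exocyclic alkene may migrate into the ring. The fallback sets out from 19 and works at low temperature. NaHMDS (3.3 equiv, THF, −78 °C) forms the bis-carboxylate lactone enolate, the same kind of anion used for alpha-alkylation of paraconic acids. Eschenmoser's salt traps it as the alpha-(dimethylaminomethyl) lactone diacid F3. MeI in MeOH/KHCO3 quaternises the nitrogen selectively to the trimethylammonium iodide F4. Aqueous NaHCO3 then induces beta-elimination, and acidification rejoins the route at 22.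

Step 3. Enolisation may be incomplete or not confined to the imide side, facial selectivity may be poor, or retro-aldol cleavage may occur during lactonisation. The fallback sets the relative configuration by equilibration and separates the enantiomers with the same auxiliary; it sets out from 6. The lithium enolate of dimethyl succinate (LDA, THF, −78 °C) is added to 6. The crude aldol is lactonised (p-TsOH) and equilibrated with DBU to racemic trans methyl 2-(hept-6-en-1-yl)-5-oxooxolane-3-carboxylate F5. LiOH followed by HCl gives the racemic trans acid F6. Pivaloyl chloride/Et3N gives the mixed pivalic anhydride F7, which acylates 3. The two diastereomeric imides, 10 and its (2S,3R) isomer F8, are separated by chromatography or crystallisation, and the route is rejoined at 10.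

**Further compounds**
F1 | step 5 | 1,3-dioxoisoindolin-2-yl 6-[(2R,3S)-5-oxo-3-{[(4S)-2-oxo-4-(propan-2-yl)-1,3-oxazolidin-3-yl]carbonyl}oxolan-2-yl]hexanoate | CC(C)[C@H]1COC(=O)N1C(=O)[C@H]2CC(=O)O[C@@H]2CCCCCC(=O)ON3C(=O)c4ccccc4C3=O
F2 | step 5 | 1-(1,3-dioxoisoindolin-2-yl) 11-methyl undecanedioate | COC(=O)CCCCCCCCCC(=O)ON1C(=O)c2ccccc2C1=O
F3 | step 7 | (2R,3S)-2-(14-carboxytetradecyl)-4-[(dimethylamino)methyl]-5-oxooxolane-3-carboxylic acid (C4 not defined, lost in the elimination) | CN(C)CC1C(=O)O[C@H](CCCCCCCCCCCCCCC(=O)O)[C@H]1C(=O)O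
F4 | step 7 | {[(4S,5R)-4-carboxy-5-(14-carboxytetradecyl)-2-oxooxolan-3-yl]methyl}trimethylammonium iodide (C3 of this name not defined) | C[N+](C)(C)CC1C(=O)O[C@H](CCCCCCCCCCCCCCC(=O)O)[C@H]1C(=O)O.[I-]
F5 | step 3 | racemic trans methyl 2-(hept-6-en-1-yl)-5-oxooxolane-3-carboxylate (one enantiomer drawn) | COC(=O)[C@H]1CC(=O)O[C@@H]1CCCCCC=C
F6 | step 3 | racemic trans 2-(hept-6-en-1-yl)-5-oxooxolane-3-carboxylic acid (one enantiomer drawn) | OC(=O)[C@H]1CC(=O)O[C@@H]1CCCCCC=C
F7 | step 3 | racemic trans 2-(hept-6-en-1-yl)-5-oxooxolane-3-carboxylic pivalic anhydride (one enantiomer drawn) | CC(C)(C)C(=O)OC(=O)[C@H]1CC(=O)O[C@@H]1CCCCCC=C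
F8 | step 3 | (4S)-3-{[(2S,3R)-2-(hept-6-en-1-yl)-5-oxooxolan-3-yl]carbonyl}-4-(propan-2-yl)-1,3-oxazolidin-2-one | CC(C)[C@H]1COC(=O)N1C(=O)[C@@H]2CC(=O)O[C@H]2CCCCCC=C
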